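**Retrosynthetic overview**
- The target is reached from its bis(methoxymethyl) ether by acid hydrolysis. The keto acid comes from a 3-butylphthalide by lactone opening and oxidation, and the phthalide from a ring A benzoate carrying a silylated carbinol.
- The strategy rests on ring A: C3 (H), C4 (OMe), C5 (H) and C6 (side-chain carbon) are the diene carbons of a 6-substituted 4-methoxy-2-pyrone. C1 (carboxyl) and C2 (aryloxy) are the two carbons of an alkyne that already carries the ester and the ring B oxygen, so the hindered C2–O–aryl bond exists before ring A does.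
- The alkyne, methyl 3-aryloxypropiolate, comes from the protected ring B phenol and trichloroethylene (dichlorovinyl ether, lithium acetylide, methyl chloroformate). The phenol comes from olivetol by formylation, acetal protection and Baeyer–Villiger oxidation.
- The pyrone comes from 4-methoxy-6-methyl-2-pyrone by oxidation of the methyl group, butyl Grignard addition and silylation.
- Ring order: ring B is bought (olivetol); ring A is formed in step 9; a temporary lactone ring is closed in step 10 and opened in step 11.

Key step: step 9

Assumption (remark on the chemistry): the target has no stereocentre; the side-chain carbinol carbon is carried as a racemate from step 7 and becomes the ketone carbon in step 11, and bicyclic lactone 17 is a transient mixture of diastereomers.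

**Route**

Step 1
Reactants: 1 olivetol
Product: 3 2,4-dihydroxy-6-pentylbenzaldehyde, via aryl iminium chloride 2 (not isolated)
Conditions: POCl3 (1.2 equiv), DMF, 0 °C to rt; then H2O, 50 °C
Reagents that add atoms: N,N-dimethylformamide, CN(C)C=O; water, O
Why: Vilsmeier–Haack formylation, in which the chloroiminium ion attacks the ring carbon para to one hydroxyl and ortho to the other (the position between OH and pentyl, as is usual for 5-alkylresorcinols), and water hydrolyses iminium salt 2 to the aldehyde.

Step 2
Reactants: 3 2,4-dihydroxy-6-pentylbenzaldehyde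
Product: 4 2,4-bis(methoxymethoxy)-6-pentylbenzaldehyde
Conditions: NaH (2.5 equiv), MOMCl (2.5 equiv), DMF, 0 °C to rt
Reagents that add atoms: chloromethyl methyl ether, COCCl
Why: Double Williamson O-alkylation; full deprotonation with NaH breaks the hydrogen bond of the ortho hydroxyl to the aldehyde, so that both phenols are capped as acetals that tolerate the organolithium, thermal, fluoride and basic steps ahead.

Step 3
Reactants: 4 2,4-bis(methoxymethoxy)-6-pentylbenzaldehyde
Product: 6 2,4-bis(methoxymethoxy)-6-pentylphenol, via aryl formate 5 (not isolated)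
Conditions: mCPBA (1.3 equiv), CH2Cl2, 0 °C to rt; then K2CO3 (cat.), MeOH, rt, under Ar
Reagents that add atoms: 3-chloroperoxybenzoic acid, OOC(=O)c1cccc(Cl)c1
Why: Baeyer–Villiger (Dakin-type) oxidation, in which the electron-rich aryl group migrates in the Criegee adduct to give formate 5, which K2CO3-catalysed methanolysis cleaves to the phenol, so the aldehyde carbon is exchanged for the oxygen that will become the diaryl ether oxygen.

Step 4
Reactants: 6 2,4-bis(methoxymethoxy)-6-pentylphenol; 7 trichloroethylene
Product: 8 2-{[(E)-1,2-dichloroethenyl]oxy}-1,5-bis(methoxymethoxy)-3-pentylbenzene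
Conditions: Cl2C=CHCl (1.5 equiv), K2CO3 (2 equiv), DMF, 70 °C
Reagents that add atoms: trichloroethylene (compound 7), ClC=C(Cl)Cl
Why: Base-mediated vinylic substitution on trichloroethylene (elimination to dichloroacetylene, then anti addition of the phenoxide and protonation) gives the (E)-1,2-dichlorovinyl ether, the standard gateway to ynol ethers, and it bonds the hindered phenol oxygen to carbon while that carbon is still unhindered.

Step 5
Reactants: 8 2-{[(E)-1,2-dichloroethenyl]oxy}-1,5-bis(methoxymethoxy)-3-pentylbenzene
Product: 11 methyl 3-[2,4-bis(methoxymethoxy)-6-pentylphenoxy]prop-2-ynoate, via chloroalkynyl ether 9 (not isolated), via lithium aryloxyacetylide 10 (not isolated)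
Conditions: n-BuLi (2.2 equiv), THF, −78 to −40 °C; then ClCO2Me (1.2 equiv), −78 °C; chromatography on Et3N-deactivated silica
Reagents that add atoms: methyl chloroformate, COC(=O)Cl
Why: n-BuLi removes the vinylic proton, LiCl is lost to give chloroalkyne 9, chlorine–lithium exchange gives acetylide 10, and C-acylation of this acetylide with methyl chloroformate (standard acetylide acylation) gives the ynol ether ester.

Step 6
Reactants: 12 4-methoxy-6-methyl-2H-pyran-2-one
Product: 13 4-methoxy-6-oxo-6H-pyran-2-carbaldehyde
Conditions: SeO2 (2 equiv), 1,4-dioxane, 160 °C, sealed tube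
Reagents that add atoms: selenium dioxide, O=[Se]=O
Why: Riley oxidation with SeO2 of the 6-methyl group, which is activated as the vinylogous alpha position of the pyrone (ene reaction, 2,3-shift and loss of selenium), and the aldehyde formed has no further activated C–H.

Step 7
Reactants: 13 4-methoxy-6-oxo-6H-pyran-2-carbaldehyde; 14 butylmagnesium bromide
Product: 15 6-(1-hydroxypentyl)-4-methoxy-2H-pyran-2-one (racemic)
Conditions: BuMgBr (1.05 equiv), THF, −78 °C; then aq. NH4Cl
Reagents that add atoms: butylmagnesium bromide (compound 14), CCCC[Mg]Br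
Why: Grignard 1,2-addition at −78 °C, the aldehyde being far more electrophilic than the cross-conjugated lactone carbonyl; the new carbinol centre forms as a racemate without control, which is acceptable because step 11 oxidises it.

Step 8
Reactants: 15 6-(1-hydroxypentyl)-4-methoxy-2H-pyran-2-one
Product: 16 6-[1-(tert-butyldimethylsilyloxy)pentyl]-4-methoxy-2H-pyran-2-one (racemic)
Conditions: TBSCl (1.3 equiv), imidazole (2 equiv), DMF, rt
Reagents that add atoms: tert-butyldimethylsilyl chloride, CC(C)(C)[Si](C)(C)Cl
Why: Imidazole-promoted silylation of the secondary alcohol masks the future ketone as a thermally stable ether that keeps the pyrone electron rich for the cycloaddition.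

Step 9
Reactants: 11 methyl 3-[2,4-bis(methoxymethoxy)-6-pentylphenoxy]prop-2-ynoate; 16 6-[1-(tert-butyldimethylsilyloxy)pentyl]-4-methoxy-2H-pyran-2-one
Product: 18 methyl 2-[2,4-bis(methoxymethoxy)-6-pentylphenoxy]-6-[1-(tert-butyldimethylsilyloxy)pentyl]-4-methoxybenzoate (racemic), via bridged bicyclic lactone 17 (not isolated)
Conditions: 16 (2 equiv, excess recoverable), BHT (cat.), 1,2-dichlorobenzene (1 M), 150–160 °C, sealed tube, Ar
Reagents that add atoms: none
Why: Proposed new method: a thermal, asynchronous (4+2) cycloaddition joins pyrone C3 and C6 to the two alkyne carbons of 11 and gives bridged lactone 17, which loses CO2 by retro-(4+2) and so delivers ring A already aromatic and fully substituted; the closest known reaction type is the cycloaddition/CO2 extrusion of 4-methoxy-2-pyrones with propiolates or acetylenedicarboxylates (and, with opposite electron demand, with ynamines), but a 3-aryloxypropiolate has not been used as the alkyne. Ring A closes by intermolecular (4+2) annulation, both new bonds (C2–C3 and C1–C6) being made in the one cycloaddition, so no separate ring-closing or oxidation step is needed. No stereocentre is created: the two bridgeheads of 17 become arene carbons and the silyloxy-bearing carbon is untouched. The step needs regioselectivity, and the polarisation of the two partners is matched in both senses: pyrone C3 (beta carbon of the 4-methoxy enol ether) is the nucleophilic diene terminus and C6 the electrophilic one, while in 11 the aryloxy-bearing carbon is the electrophilic beta carbon of the ynoate and the ester-bearing carbon is the nucleophilic beta carbon of the ynol ether, so C3 should bond to the aryloxy carbon and C6 to the ester carbon. The carbinol is kept as a silyl ether so that the pyrone stays electron rich, and an aryl ynol ether has no retro-ene pathway of the kind that destroys alkyl ynol ethers on heating, which should let 11 survive the temperature required.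

Step 10
Reactants: 18 methyl 2-[2,4-bis(methoxymethoxy)-6-pentylphenoxy]-6-[1-(tert-butyldimethylsilyloxy)pentyl]-4-methoxybenzoate
Product: 20 3-butyl-7-[2,4-bis(methoxymethoxy)-6-pentylphenoxy]-5-methoxy-2-benzofuran-1(3H)-one (racemic), via hydroxy ester 19 (not isolated)
Conditions: Bu4NF (1.2 equiv), THF, 0 °C to rt; then H2O
Reagents that add atoms: none
Why: Fluoride cleaves the Si–O bond and the benzylic alkoxide of 19 attacks the neighbouring ester (5-exo-trig lactonisation with loss of methoxide), which turns the di-ortho-substituted methyl ester, otherwise very hard to saponify, into a phthalide that hydroxide opens readily.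

Step 11
Reactants: 20 3-butyl-7-[2,4-bis(methoxymethoxy)-6-pentylphenoxy]-5-methoxy-2-benzofuran-1(3H)-one
Product: 22 2-[2,4-bis(methoxymethoxy)-6-pentylphenoxy]-4-methoxy-6-pentanoylbenzoic acid, via sodium hydroxy carboxylate 21 (not isolated)
Conditions: NaOH (3 equiv), t-BuOH/H2O, 70 °C; then KMnO4 (0.7 equiv, portionwise), 0 °C; filtration; 1 M HCl to pH 3, 0 °C
Reagents that add atoms: sodium hydroxide, [Na+].[OH-]
Why: Hydroxide opens the lactone to carboxylate 21, which cannot re-close in base, and cold alkaline KMnO4 oxidises the secondary benzylic alcohol (a classical conversion of 3-alkylphthalides into 2-acylbenzoic acids) faster than it attacks aryl ethers, acetals or the pentyl chain, erasing the carbinol centre.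

Step 12
Reactants: 22 2-[2,4-bis(methoxymethoxy)-6-pentylphenoxy]-4-methoxy-6-pentanoylbenzoic acid
Product: 23 2-(2,4-dihydroxy-6-pentylphenoxy)-4-methoxy-6-pentanoylbenzoic acid (target)
Conditions: 2 M aq. HCl/THF (1:1), 0.01 M, 45 °C, Ar
Reagents that add atoms: none
Why: Acid-catalysed hydrolysis of the two aryl methoxymethyl acetals through oxocarbenium ions; water and THF are used instead of an alcohol so that the 2-acylbenzoic acid cannot form a pseudo-ester, and high dilution under argon limits recapture of formaldehyde by, and air oxidation of, the free ring B phenols.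

**Compound list**
1 | olivetol (5-pentylbenzene-1,3-diol) | CCCCCc1cc(O)cc(O)c1 | starting material
2 | [(2,4-dihydroxy-6-pentylphenyl)methylidene]dimethylammonium chloride | CCCCCc1cc(O)cc(O)c1C=[N+](C)C.[Cl-] | intermediate (not isolated)
3 | 2,4-dihydroxy-6-pentylbenzaldehyde | CCCCCc1cc(O)cc(O)c1C=O | intermediate
4 | 2,4-bis(methoxymethoxy)-6-pentylbenzaldehyde | CCCCCc1cc(OCOC)cc(OCOC)c1C=O | intermediate
5 | 2,4-bis(methoxymethoxy)-6-pentylphenyl formate | CCCCCc1cc(OCOC)cc(OCOC)c1OC=O | intermediate (not isolated)
6 | 2,4-bis(methoxymethoxy)-6-pentylphenol | CCCCCc1cc(OCOC)cc(OCOC)c1O | intermediate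
7 | trichloroethylene | ClC=C(Cl)Cl | starting material
8 | 2-{[(E)-1,2-dichloroethenyl]oxy}-1,5-bis(methoxymethoxy)-3-pentylbenzene | Cl/C=C(Cl)\Oc1c(CCCCC)cc(OCOC)cc1OCOC | intermediate
9 | 2-[(chloroethynyl)oxy]-1,5-bis(methoxymethoxy)-3-pentylbenzene | ClC#COc1c(CCCCC)cc(OCOC)cc1OCOC | intermediate (not isolated)
10 | lithium [2,4-bis(methoxymethoxy)-6-pentylphenoxy]acetylide | [Li]C#COc1c(CCCCC)cc(OCOC)cc1OCOC | intermediate (not isolated)
11 | methyl 3-[2,4-bis(methoxymethoxy)-6-pentylphenoxy]prop-2-ynoate | CCCCCc1cc(OCOC)cc(OCOC)c1OC#CC(=O)OC | intermediate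
12 | 4-methoxy-6-methyl-2H-pyran-2-one | Cc1cc(OC)cc(=O)o1 | starting material
13 | 4-methoxy-6-oxo-6H-pyran-2-carbaldehyde | O=Cc1cc(OC)cc(=O)o1 | intermediate
14 | butylmagnesium bromide | CCCC[Mg]Br | starting material
15 | 6-(1-hydroxypentyl)-4-methoxy-2H-pyran-2-one (racemic) | CCCCC(O)c1cc(OC)cc(=O)o1 | intermediate
16 | 6-[1-(tert-butyldimethylsilyloxy)pentyl]-4-methoxy-2H-pyran-2-one (racemic) | CCCCC(O[Si](C)(C)C(C)(C)C)c1cc(OC)cc(=O)o1 | intermediate
17 | methyl 6-[2,4-bis(methoxymethoxy)-6-pentylphenoxy]-1-[1-(tert-butyldimethylsilyloxy)pentyl]-8-methoxy-3-oxo-2-oxabicyclo[2.2.2]octa-5,7-diene-5-carboxylate (mixture of diastereomers) | O=C1OC2(C(CCCC)O[Si](C)(C)C(C)(C)C)C=C(OC)C1C(Oc3c(CCCCC)cc(OCOC)cc3OCOC)=C2C(=O)OC | intermediate (not isolated)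
18 | methyl 2-[2,4-bis(methoxymethoxy)-6-pentylphenoxy]-6-[1-(tert-butyldimethylsilyloxy)pentyl]-4-methoxybenzoate (racemic) | CCCCCc1cc(OCOC)cc(OCOC)c1Oc1cc(OC)cc(C(CCCC)O[Si](C)(C)C(C)(C)C)c1C(=O)OC | intermediate
19 | methyl 2-[2,4-bis(methoxymethoxy)-6-pentylphenoxy]-6-(1-hydroxypentyl)-4-methoxybenzoate (racemic) | CCCCCc1cc(OCOC)cc(OCOC)c1Oc1cc(OC)cc(C(O)CCCC)c1C(=O)OC | intermediate (not isolated)
20 | 3-butyl-7-[2,4-bis(methoxymethoxy)-6-pentylphenoxy]-5-methoxy-2-benzofuran-1(3H)-one (racemic) | CCCCC1OC(=O)c2c(Oc3c(CCCCC)cc(OCOC)cc3OCOC)cc(OC)cc21 | intermediate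
21 | sodium 2-[2,4-bis(methoxymethoxy)-6-pentylphenoxy]-6-(1-hydroxypentyl)-4-methoxybenzoate (racemic) | CCCCCc1cc(OCOC)cc(OCOC)c1Oc1cc(OC)cc(C(O)CCCC)c1C(=O)[O-].[Na+] | intermediate (not isolated)
22 | 2-[2,4-bis(methoxymethoxy)-6-pentylphenoxy]-4-methoxy-6-pentanoylbenzoic acid | CCCCCc1cc(OCOC)cc(OCOC)c1Oc1cc(OC)cc(C(=O)CCCC)c1C(=O)O | intermediate
23 | 2-(2,4-dihydroxy-6-pentylphenoxy)-4-methoxy-6-pentanoylbenzoic acid | CCCCCc1cc(O)cc(O)c1Oc1cc(OC)cc(C(=O)CCCC)c1C(=O)O | target

**Step count**
Total: 12 steps (ring B alkyne branch, steps 1–5; pyrone branch, steps 6–8; union and endgame, steps 9–12).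
Longest linear sequence: 9 steps (steps 1–5 and 9–12, from olivetol).

**Steps most likely to fail**

1. Step 9. The cycloaddition may be slower than thermal oligomerisation or adventitious hydration of the push–pull alkyne, and the branched C6 side chain may slow the bonding of C6 to the ester carbon or erode the regioselectivity. The fallback uses known chemistry, sets out from phenol 6 and returns at phthalide 20. Commercial 3,5-dibromoanisole is deprotonated between the two bromines with lithium diisopropylamide (LiN(i-Pr)2, THF, −78 °C) and acylated with methyl chloroformate to give methyl 2,6-dibromo-4-methoxybenzoate F1. One bromine is exchanged with i-PrMgCl·LiCl (THF, −40 °C) to give methyl 2-bromo-6-(chloromagnesio)-4-methoxybenzoate F2, which adds to pentanal. On warming, the alkoxide closes onto the ester and, after aq. NH4Cl, should give 7-bromo-3-butyl-5-methoxy-2-benzofuran-1(3H)-one F3. A copper-catalysed Ullmann ether synthesis of F3 with 6 (CuI, picolinic acid, K3PO4, DMSO, 90 °C), assisted by the ortho lactone carbonyl, should then give 20, after which steps 11 and 12 follow unchanged.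

2. Step 11. Permanganate may not discriminate fully between the benzylic alkoxide and the electron-rich ring B or its benzylic methylene, and unoxidised hydroxy acid would re-lactonise on acidification. The fallback sets out from 20 and returns at 22. The lactone is opened with NaOH as in step 11 to give 21, the salt is dried and alkylated with benzyl bromide in DMF at rt to give benzyl 2-[2,4-bis(methoxymethoxy)-6-pentylphenoxy]-6-(1-hydroxypentyl)-4-methoxybenzoate F4. This is oxidised at once with Dess–Martin periodinane (NaHCO3, CH2Cl2, 0 °C) to benzyl 2-[2,4-bis(methoxymethoxy)-6-pentylphenoxy]-4-methoxy-6-pentanoylbenzoate F5. Hydrogenolysis (H2, 1 atm, Pd/C, EtOAc, rt) should then free acid 22.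

3. Step 5. The acetylide may be over-acylated by the chloroformate, and the ynol ether ester may be lost by hydration or addition–elimination during quench and chromatography. The fallback sets out from 8 and returns at 11. Treatment of 8 with n-BuLi (2.2 equiv, THF, −78 °C) and a methanol quench gives the terminal ynol ether 2-(ethynyloxy)-1,5-bis(methoxymethoxy)-3-pentylbenzene F6, which is isolated. A catalytic C–H carboxylation under mild base (AgI cat., Cs2CO3, CO2 1 atm, DMF, 40 °C) gives cesium 3-[2,4-bis(methoxymethoxy)-6-pentylphenoxy]prop-2-ynoate F7, which is methylated in the same flask with MeI to give 11 without exposure to an organolithium or an acid chloride.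

**Further compounds**
F1 | step 9 | methyl 2,6-dibromo-4-methoxybenzoate | COC(=O)c1c(Br)cc(OC)cc1Br
F2 | step 9 | methyl 2-bromo-6-(chloromagnesio)-4-methoxybenzoate | COC(=O)c1c(Br)cc(OC)cc1[Mg]Cl
F3 | step 9 | 7-bromo-3-butyl-5-methoxy-2-benzofuran-1(3H)-one (racemic) | CCCCC1OC(=O)c2c(Br)cc(OC)cc21
F4 | step 11 | benzyl 2-[2,4-bis(methoxymethoxy)-6-pentylphenoxy]-6-(1-hydroxypentyl)-4-methoxybenzoate (racemic) | CCCCCc1cc(OCOC)cc(OCOC)c1Oc1cc(OC)cc(C(O)CCCC)c1C(=O)OCc1ccccc1
F5 | step 11 | benzyl 2-[2,4-bis(methoxymethoxy)-6-pentylphenoxy]-4-methoxy-6-pentanoylbenzoate | CCCCCc1cc(OCOC)cc(OCOC)c1Oc1cc(OC)cc(C(=O)CCCC)c1C(=O)OCc1ccccc1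
F6 | step 5 | 2-(ethynyloxy)-1,5-bis(methoxymethoxy)-3-pentylbenzene | C#COc1c(CCCCC)cc(OCOC)cc1OCOC
F7 | step 5 | cesium 3-[2,4-bis(methoxymethoxy)-6-pentylphenoxy]prop-2-ynoate | [Cs+].[O-]C(=O)C#COc1c(CCCCC)cc(OCOC)cc1OCOC
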